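**Retrosynthetic overview**

1. Ring atoms are numbered as in the target name: C1 carries OAc, C2 the ethylidene (side chain C1′H=, C2′H2Br), C3 Cl, C4 the two methyls, C5 Br, C6 is CH2. The last steps install acetate, allylic bromide and chloride; the C3 chloride comes by inversion from an equatorial allylic alcohol.
2. Key disconnection (the only ring, a six-membered carbocycle): bonds C2–C3 and C1–C6 are made in one flask from a Z-alkenyl iodide holding C1 as a dibenzyl acetal and 2,2-dimethylbut-3-enal, by asymmetric alkenylzinc addition followed by TiBr4-triggered acetal–Prins closure through the vinyl group, with bromide ending at C5.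
3. Enabling feature: ring atom C2 is an sp2 carbon between the two heteroatom-bearing ring carbons C1 and C3, so it can act as an alkenyl anion toward a C3 aldehyde while C1 waits as a latent oxocarbenium ion; the C6H2–C5HBr edge beside quaternary C4 is the imprint of a vinyl group that takes carbon at its CH2 end and bromide at its CH end.
4. The C3 carbinol from the key step relays absolute configuration to C1 and C5 through allylic 1,3-strain, is then erased (oxidation) and reset (Luche reduction) for the inverting chlorination.
5. Precursors: the alkenyl iodide from 3,3-diethoxyprop-1-yne in four steps (geometry from directed trans-hydroalumination/iodination); the aldehyde from 2,2-dimethylbut-3-en-1-ol in one step.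

Key step: step 6

Remark: 3,3-diethoxyprop-1-yne, benzyl alcohol and 2,2-dimethylbut-3-en-1-ol are taken as commercial; the facial sense of (+)-MIB (Re face of the aldehyde) is assigned by the usual model for amino-alcohol-catalysed organozinc additions, (−)-MIB being Si-selective.

**Route**

Step 1
Reactants: 1 3,3-diethoxyprop-1-yne; 2 benzyl alcohol
Product: 3 3,3-bis(benzyloxy)prop-1-yne
Conditions: 2 (2.5 equiv in all), TsOH (cat.), cyclohexane, reflux, EtOH distilled off
Reagents that add atoms: benzyl alcohol (the second equivalent of 2), OCc1ccccc1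
Why: Acid-catalysed transacetalisation consumes two equivalents of benzyl alcohol, one for each ethoxy group, and is driven to the dibenzyl acetal by removal of ethanol, so that the oxygen later left on C1 can be freed with BCl3; no stereocentre is formed.

Step 2
Reactants: 3 3,3-bis(benzyloxy)prop-1-yne
Product: 4 4,4-bis(benzyloxy)but-2-yn-1-ol
Conditions: n-BuLi, THF, −78 °C; (CH2O)n, −78 °C → rt; H2O
Reagents that add atoms: formaldehyde (as paraformaldehyde), C=O
Why: Deprotonation of the terminal alkyne and 1,2-addition to formaldehyde (alkynylation of an aldehyde) gives the propargylic alcohol whose hydroxyl directs the next step; no stereocentre is formed.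

Step 3
Reactants: 4 4,4-bis(benzyloxy)but-2-yn-1-ol
Product: 6 (Z)-4,4-bis(benzyloxy)-3-iodobut-2-en-1-ol, via alkenylaluminate 5 (not isolated)
Conditions: NaAlH2(OCH2CH2OMe)2, THF, 0 °C; I2, −78 → 0 °C
Reagents that add atoms: iodine, [I][I]
Why: Hydroxyl-directed trans-hydroalumination of a propargylic alcohol puts aluminium on the distal alkyne carbon inside a five-membered ring, and iododealumination with retention leaves I and CH2OH cis, which fixes the alkene geometry of the target here.

Step 4
Reactants: 6 (Z)-4,4-bis(benzyloxy)-3-iodobut-2-en-1-ol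
Product: 7 (Z)-1,1,4-tris(benzyloxy)-2-iodobut-2-ene
Conditions: NaH, BnBr, Bu4NI (cat.), THF, 0 °C → rt
Reagents that add atoms: benzyl bromide, BrCc1ccccc1
Why: Williamson etherification caps the primary alcohol so that it survives t-BuLi and TiBr4; the alkene geometry is untouched.

Step 5
Reactants: 8 2,2-dimethylbut-3-en-1-ol
Product: 9 2,2-dimethylbut-3-enal
Conditions: TEMPO (cat.), PhI(OAc)2, CH2Cl2, rt; used as a dried CH2Cl2/toluene solution
Reagents that add atoms: none
Why: Oxoammonium (TEMPO) oxidation stops at the aldehyde, which can neither enolise nor move its double bond into conjugation because the alpha carbon is quaternary.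

Step 6
Reactants: 7 (Z)-1,1,4-tris(benzyloxy)-2-iodobut-2-ene; 9 2,2-dimethylbut-3-enal
Product: 13 (1S,2E,3R,5R)-1-benzyloxy-2-(2-benzyloxyethylidene)-5-bromo-3-hydroxy-4,4-dimethylcyclohexane, via alkenyllithium 10 (not isolated), via alkenylzinc bromide 11 (not isolated), via bromozinc alkoxide 12 (not isolated)
Conditions: t-BuLi (2 equiv), Et2O, −78 °C; ZnBr2, −78 → 0 °C; TEEDA (N,N,N′,N′-tetraethylethylenediamine), (+)-MIB (3-exo-morpholinoisoborneol, 10 mol %), 9, toluene, 0 °C; solvent switch to CH2Cl2 in the same flask, TiBr4 (4 equiv), −78 °C; aqueous work-up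
Reagents that add atoms: titanium tetrabromide, Br[Ti](Br)(Br)Br
Why: Proposed new method: iodine–lithium exchange with retention, transmetallation to the alkenylzinc bromide and (+)-MIB-catalysed addition to the Re face of 9 form the C2–C3 bond and the (S)-carbinol (closest known type: amino-alcohol-catalysed alkenylzinc addition to aldehydes), after which TiBr4 ionises the dibenzyl acetal to an O-benzyl oxocarbenium ion at C1, the pendant vinyl group attacks it through its CH2 terminus to form the C1–C6 bond, and bromide from the titanate caps the secondary cation at C5 (closest known types: acetal-initiated Prins or cation–olefin cyclisation with halide termination, and one-flask aldol–Prins cascades run with TiBr4). The single ring closes in a 6-endo-trig mode with respect to the vinyl group and exo with respect to the C=O+ bond, through a chair transition state. C3 is set by the catalyst, while C1 and C5 are set by the substrate: allylic 1,3-strain with the cis CH2OBn group of the alkylidene forces the C3–O bond axial, the benzyloxy group of the oxocarbenium ion sits equatorial, and anti addition across the vinyl group delivers bromide equatorially, so OBn and Br should be cis to each other and trans to the C3 oxygen. The step needs attack at C1 instead of the side-chain terminus of the alkoxyallyl cation, which the higher charge at the oxygen-bearing carbon and the non-chelating O-alkyl oxocarbenium ion should secure, and it needs bromide capture to outrun a 1,2-methyl shift from C4, which the low temperature and the bromide-rich counter-ion should favour. The alkene geometry is carried through from 7 because exchange, transmetallation and addition all proceed with retention.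

Step 7
Reactants: 13 (1S,2E,3R,5R)-1-benzyloxy-2-(2-benzyloxyethylidene)-5-bromo-3-hydroxy-4,4-dimethylcyclohexane
Product: 14 (1S,2Z,5R)-1-benzyloxy-2-(2-benzyloxyethylidene)-5-bromo-4,4-dimethylcyclohexan-3-one
Conditions: DMP (triacetoxyperiodinane), CH2Cl2, 0 °C → rt
Reagents that add atoms: none
Why: Periodinane oxidation converts the hindered axial allylic alcohol into the enone without touching the alkyl bromide or the benzyl ethers, and so erases the relay stereocentre for resetting.

Step 8
Reactants: 14 (1S,2Z,5R)-1-benzyloxy-2-(2-benzyloxyethylidene)-5-bromo-4,4-dimethylcyclohexan-3-one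
Product: 15 (1S,2E,3S,5R)-1-benzyloxy-2-(2-benzyloxyethylidene)-5-bromo-3-hydroxy-4,4-dimethylcyclohexane
Conditions: NaBH4, CeCl3·7H2O, MeOH, −78 °C
Reagents that add atoms: none
Why: In this Luche 1,2-reduction hydride should add axially, anti to the axial C4 methyl group (torsional control), giving the equatorial C3 alcohol cis to OBn and Br; the allylic strain between the C3 oxygen and the side chain is already present in 14 and does not rise on the way.

Step 9
Reactants: 15 (1S,2E,3S,5R)-1-benzyloxy-2-(2-benzyloxyethylidene)-5-bromo-3-hydroxy-4,4-dimethylcyclohexane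
Product: 16 (1S,2Z,3R,5R)-1-benzyloxy-2-(2-benzyloxyethylidene)-5-bromo-3-chloro-4,4-dimethylcyclohexane
Conditions: PPh3, Cl3CC(O)CCl3, CH2Cl2, 0 °C
Reagents that add atoms: hexachloroacetone, ClC(Cl)(Cl)C(=O)C(Cl)(Cl)Cl
Why: Deoxychlorination of an allylic alcohol with PPh3/hexachloroacetone goes by SN2 displacement of the alkoxyphosphonium ion with inversion and little allylic transposition, and here inversion also relieves the allylic 1,3-strain of the equatorial C–O bond, so the axial C3 chloride of the target should result.

Step 10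
Reactants: 16 (1S,2Z,3R,5R)-1-benzyloxy-2-(2-benzyloxyethylidene)-5-bromo-3-chloro-4,4-dimethylcyclohexane
Product: 17 (1S,2Z,3R,5R)-5-bromo-3-chloro-2-(2-hydroxyethylidene)-4,4-dimethylcyclohexan-1-ol
Conditions: BCl3, C6HMe5, CH2Cl2, −78 °C; H2O
Reagents that add atoms: none
Why: Lewis-acid debenzylation with BCl3 and pentamethylbenzene as cation scavenger cleaves both benzyl ethers at the benzylic C–O bond at low temperature, leaving the alkene, the alkyl bromide and the C1 and C3 configurations alone.

Step 11
Reactants: 17 (1S,2Z,3R,5R)-5-bromo-3-chloro-2-(2-hydroxyethylidene)-4,4-dimethylcyclohexan-1-ol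
Product: 18 (1S,2Z,3R,5R)-5-bromo-2-(2-bromoethylidene)-3-chloro-4,4-dimethylcyclohexan-1-ol
Conditions: CBr4 (1.05 equiv), PPh3, CH2Cl2, −20 → 0 °C
Reagents that add atoms: carbon tetrabromide, BrC(Br)(Br)Br
Why: In this Appel bromination the primary allylic alcohol forms its alkoxyphosphonium ion far faster than the secondary C1 alcohol and is displaced by bromide (SN2), so only the side-chain hydroxyl is exchanged.

Step 12
Reactants: 18 (1S,2Z,3R,5R)-5-bromo-2-(2-bromoethylidene)-3-chloro-4,4-dimethylcyclohexan-1-ol
Product: 19 (1S,2Z,3R,5R)-5-bromo-2-(2-bromoethylidene)-3-chloro-4,4-dimethylcyclohexyl acetate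
Conditions: Ac2O, TMSOTf (cat.), CH2Cl2, −40 °C
Reagents that add atoms: acetic anhydride, CC(=O)OC(C)=O
Why: Acid-catalysed acetylation esterifies the secondary alcohol with retention and avoids amine bases that would be alkylated by the allylic bromide.

**Compound list**

1 | 3,3-diethoxyprop-1-yne | C#CC(OCC)OCC | starting material
2 | benzyl alcohol | OCc1ccccc1 | starting material
3 | 3,3-bis(benzyloxy)prop-1-yne | C#CC(OCc1ccccc1)OCc1ccccc1 | intermediate
4 | 4,4-bis(benzyloxy)but-2-yn-1-ol | OCC#CC(OCc1ccccc1)OCc1ccccc1 | intermediate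
5 | sodium cyclic alkenylaluminate from 4 (Al on the acetal-bearing alkene carbon and on the CH2O oxygen, two 2-methoxyethoxy ligands) | [Na+].COCCO[Al-]1(OCCOC)OC/C=C1/C(OCc1ccccc1)OCc1ccccc1 | intermediate
6 | (Z)-4,4-bis(benzyloxy)-3-iodobut-2-en-1-ol | I/C(=C\CO)C(OCc1ccccc1)OCc1ccccc1 | intermediate
7 | (Z)-1,1,4-tris(benzyloxy)-2-iodobut-2-ene | I/C(=C\COCc1ccccc1)C(OCc1ccccc1)OCc1ccccc1 | intermediate
8 | 2,2-dimethylbut-3-en-1-ol | C=CC(C)(C)CO | starting material
9 | 2,2-dimethylbut-3-enal | C=CC(C)(C)C=O | intermediate
10 | [(E)-1,1,4-tris(benzyloxy)but-2-en-2-yl]lithium (Li cis to CH2OBn) | [Li]/C(=C\COCc1ccccc1)C(OCc1ccccc1)OCc1ccccc1 | intermediate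
11 | bromo[(Z)-1,1,4-tris(benzyloxy)but-2-en-2-yl]zinc | Br[Zn]/C(=C\COCc1ccccc1)C(OCc1ccccc1)OCc1ccccc1 | intermediate
12 | bromozinc alkoxide of (4S,5E)-7-benzyloxy-5-[bis(benzyloxy)methyl]-3,3-dimethylhepta-1,5-dien-4-ol | C=CC(C)(C)[C@H](O[Zn]Br)/C(=C\COCc1ccccc1)C(OCc1ccccc1)OCc1ccccc1 | intermediate
13 | (1S,2E,3R,5R)-1-benzyloxy-2-(2-benzyloxyethylidene)-5-bromo-3-hydroxy-4,4-dimethylcyclohexane (OH trans to OBn and Br) | c1ccccc1CO[C@H]2C[C@@H](Br)C(C)(C)[C@H](O)/C2=C\COCc1ccccc1 | intermediate
14 | (1S,2Z,5R)-1-benzyloxy-2-(2-benzyloxyethylidene)-5-bromo-4,4-dimethylcyclohexan-3-one | c1ccccc1CO[C@H]2C[C@@H](Br)C(C)(C)C(=O)/C2=C\COCc1ccccc1 | intermediate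
15 | (1S,2E,3S,5R)-1-benzyloxy-2-(2-benzyloxyethylidene)-5-bromo-3-hydroxy-4,4-dimethylcyclohexane (OH cis to OBn and Br) | c1ccccc1CO[C@H]2C[C@@H](Br)C(C)(C)[C@@H](O)/C2=C\COCc1ccccc1 | intermediate
16 | (1S,2Z,3R,5R)-1-benzyloxy-2-(2-benzyloxyethylidene)-5-bromo-3-chloro-4,4-dimethylcyclohexane | c1ccccc1CO[C@H]2C[C@@H](Br)C(C)(C)[C@H](Cl)/C2=C\COCc1ccccc1 | intermediate
17 | (1S,2Z,3R,5R)-5-bromo-3-chloro-2-(2-hydroxyethylidene)-4,4-dimethylcyclohexan-1-ol | O[C@H]1C[C@@H](Br)C(C)(C)[C@H](Cl)/C1=C\CO | intermediate
18 | (1S,2Z,3R,5R)-5-bromo-2-(2-bromoethylidene)-3-chloro-4,4-dimethylcyclohexan-1-ol | O[C@H]1C[C@@H](Br)C(C)(C)[C@H](Cl)/C1=C\CBr | intermediate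
19 | (1S,2Z,3R,5R)-5-bromo-2-(2-bromoethylidene)-3-chloro-4,4-dimethylcyclohexyl acetate | CC(=O)O[C@H]1C[C@@H](Br)C(C)(C)[C@H](Cl)/C1=C\CBr | target

**Step count**

Total steps: 12. Longest linear sequence: 11 (steps 1–4 and 6–12).

**Steps most likely to fail**

Step 6 (proposed new method). The amine and zinc salts of the first stage may intercept TiBr4, the metal alkoxide at C3 may ionise, or a 1,2-methyl shift from C4 may outrun bromide capture. The fallback uses known chemistry in separate operations with the C3 oxygen masked, and sets out from 7 and 9. The alkenylzinc addition is worked up on its own to give (4S,5E)-7-benzyloxy-5-[bis(benzyloxy)methyl]-3,3-dimethylhepta-1,5-dien-4-ol F1. TBSOTf and 2,6-lutidine convert it into its tert-butyldimethylsilyl ether F2. SnBr4 in CH2Cl2 at −78 °C (acetal-initiated Prins cyclisation with bromide termination, free of amines and zinc) closes the ring to (1S,2Z,3R,5R)-1-benzyloxy-2-(2-benzyloxyethylidene)-5-bromo-3-(tert-butyldimethylsilyloxy)-4,4-dimethylcyclohexane F3. HF·pyridine removes the silyl group and the route is rejoined at 13.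

Step 9. Chloride may enter at the side-chain carbon with allylic transposition, or the strained alkoxyphosphonium ion may ionise with loss of regiocontrol. The fallback places the chloride before the ring is closed and sets out from 7 and 9. The alkenylzinc addition run with (−)-MIB gives the enantiomeric carbinol (4R,5E)-7-benzyloxy-5-[bis(benzyloxy)methyl]-3,3-dimethylhepta-1,5-dien-4-ol F4. PPh3/hexachloroacetone converts it with inversion into (4S,5Z)-7-benzyloxy-5-[bis(benzyloxy)methyl]-4-chloro-3,3-dimethylhepta-1,5-diene F5. SnBr4-mediated Prins cyclisation of F5, in which the same allylic strain should place the C–Cl bond axial, gives 16 directly, where the route is rejoined.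

Step 8. Hydride may be delivered from the equatorial side, because the strained equatorial alcohol is the less stable epimer; this would return 13. The fallback bypasses steps 7–9 and makes no new compound (F0). It sets out from 13: chlorosulfite formation with SOCl2 in Et2O without base, and collapse by the SNi pathway with retention, should convert the axial alcohol directly into the axial chloride 16, where the route is rejoined.

Further compounds

F1 | step 6 | (4S,5E)-7-benzyloxy-5-[bis(benzyloxy)methyl]-3,3-dimethylhepta-1,5-dien-4-ol | C=CC(C)(C)[C@H](O)/C(=C\COCc1ccccc1)C(OCc1ccccc1)OCc1ccccc1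
F2 | step 6 | tert-butyldimethylsilyl ether of (4S,5E)-7-benzyloxy-5-[bis(benzyloxy)methyl]-3,3-dimethylhepta-1,5-dien-4-ol | C=CC(C)(C)[C@H](O[Si](C)(C)C(C)(C)C)/C(=C\COCc1ccccc1)C(OCc1ccccc1)OCc1ccccc1
F3 | step 6 | (1S,2Z,3R,5R)-1-benzyloxy-2-(2-benzyloxyethylidene)-5-bromo-3-(tert-butyldimethylsilyloxy)-4,4-dimethylcyclohexane | c1ccccc1CO[C@H]2C[C@@H](Br)C(C)(C)[C@H](O[Si](C)(C)C(C)(C)C)/C2=C\COCc1ccccc1
F4 | step 9 | (4R,5E)-7-benzyloxy-5-[bis(benzyloxy)methyl]-3,3-dimethylhepta-1,5-dien-4-ol | C=CC(C)(C)[C@@H](O)/C(=C\COCc1ccccc1)C(OCc1ccccc1)OCc1ccccc1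
F5 | step 9 | (4S,5Z)-7-benzyloxy-5-[bis(benzyloxy)methyl]-4-chloro-3,3-dimethylhepta-1,5-diene | C=CC(C)(C)[C@H](Cl)/C(=C\COCc1ccccc1)C(OCc1ccccc1)OCc1ccccc1
F0 | step 8 | none | none
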